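**Retrosynthetic overview**

1. Denticulatolide is opened last at the 1,2-dioxane (C8–O–O–C11): H2O2 joins a (7S,8S)-7,8-epoxide (inversion at C8) and an (11R)-allylic mesylate (inversion at C11). The γ-lactone comes from a C2/C16 diol by oxidation, and C7–OAc from the epoxide oxygen.
2. The strategy rests on the unit C2(O)–C3H=C4(C18H3)–C5 of the 14-membered carbocycle: an E-trisubstituted alkene next to the lactone oxygen. It is read as a propargylic alcohol C2–C3≡C4 (hydroxyl-directed anti-hydroalumination, iodide then methyl at C4), so the ring is cut at C3≡C4 by ring-closing alkyne metathesis.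
3. The bis(methylalkyne) is built from (R)-carvone (C1, C11–C17, C20; ring cleaved between the carbonyl and the α′-carbon), 1-propynylmagnesium bromide (C3; Felkin–Anh addition sets C2) and bromide 5 from hex-4-yn-1-ol (C4–C9, C19). A CBS reduction sets C11.
4. Ring order: 14-membered carbocycle (step 16), γ-lactone (step 20), oxirane (step 21), 1,2-dioxane (step 24).

Key step: step 16

Assumption: cembrane numbering is used throughout (C1–C14 ring carbons; C15, C16, C17 the lactone α-carbon, carbonyl and exocyclic methylene; C18–C20 the methyls on C4, C8, C12), and anhydrous ethereal H2O2 is taken as obtainable by extraction of the commercial aqueous reagent.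

**Route**

Step 1
Reactants: 1 hex-4-yn-1-ol
Product: 3 ethyl (E)-2-methylnon-2-en-7-ynoate, via hex-4-ynal 2 (not isolated)
Conditions: TEMPO (cat.), PhI(OAc)2, CH2Cl2, rt; then Ph3P=C(Me)CO2Et, rt
Reagents that add atoms: ethyl 2-(triphenylphosphoranylidene)propanoate, CCOC(=O)C(C)=P(c1ccccc1)(c1ccccc1)c1ccccc1
Why: oxoammonium oxidation gives the volatile aldehyde, which is trapped in the same flask by Wittig olefination; the α-branched stabilised ylide should give the E-trisubstituted enoate (the later C7=C8).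

Step 2
Reactants: 3 ethyl (E)-2-methylnon-2-en-7-ynoate
Product: 4 (E)-2-methylnon-2-en-7-yn-1-ol
Conditions: DIBAL-H, CH2Cl2, −78 → 0 °C
Reagents that add atoms: none
Why: 1,2-reduction of the enoate by DIBAL-H gives the allylic alcohol and leaves the internal alkyne and the alkene geometry untouched.

Step 3
Reactants: 4 (E)-2-methylnon-2-en-7-yn-1-ol
Product: 5 (E)-1-bromo-2-methylnon-2-en-7-yne
Conditions: CBr4, PPh3, CH2Cl2, 0 °C
Reagents that add atoms: carbon tetrabromide, BrC(Br)(Br)Br
Why: Appel bromination of a primary allylic alcohol proceeds by SN2 at the primary carbon, so no allylic transposition or E/Z loss is expected.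

Step 4
Reactants: 6 (R)-(−)-carvone
Product: 7 (R)-10-chlorocarvone
Conditions: Ca(OCl)2, CO2 (s), CH2Cl2/H2O, 0 °C
Reagents that add atoms: calcium hypochlorite, [Ca+2].[O-]Cl.[O-]Cl
Why: ene-type allylic chlorination by HOCl attacks only the electron-rich 1,1-disubstituted alkene (the enone alkene is electron-poor), functionalising the carbon that becomes C16 without touching the stereocentre.

Step 5
Reactants: 7 (R)-10-chlorocarvone
Product: 9 (R)-10-hydroxycarvone, via acetate 8 (not isolated)
Conditions: KOAc, Bu4NI (cat.), DMF, 50 °C; then K2CO3 (cat.), MeOH, 0 °C → rt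
Reagents that add atoms: potassium acetate, CC(=O)[O-].[K+]
Why: SN2 displacement of the primary allylic chloride by the weakly basic acetate avoids enolate chemistry of the enone, and transesterification then frees the alcohol.

Step 6
Reactants: 9 (R)-10-hydroxycarvone
Product: 10 (R)-10-(tert-butyldimethylsilyloxy)carvone
Conditions: TBSCl, imidazole, DMF, 0 °C → rt
Reagents that add atoms: tert-butyldimethylsilyl chloride, CC(C)(C)[Si](C)(C)Cl
Why: standard silylation of a primary alcohol gives an ether robust to the base, Grignard and metathesis steps that follow.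

Step 7
Reactants: 10 (R)-10-(tert-butyldimethylsilyloxy)carvone
Product: 13 trans-6-hydroxy-10-(tert-butyldimethylsilyloxy)carvone, via silyl dienol ether 11 (not isolated), via silyloxy ketone 12 (not isolated)
Conditions: LDA, TMSCl (in situ quench), THF, −78 °C; mCPBA, NaHCO3, CH2Cl2, −20 → 0 °C; citric acid, MeOH, rt
Reagents that add atoms: 3-chloroperoxybenzoic acid, OOC(=O)c1cccc(Cl)c1
Why: Rubottom oxidation: kinetic α′-deprotonation gives the cross-conjugated silyl dienol ether, whose enol-ether double bond is by far the most electron-rich site for the peracid; the new carbinol centre (expected trans to the C5 substituent) is destroyed in step 8.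

Step 8
Reactants: 13 trans-6-hydroxy-10-(tert-butyldimethylsilyloxy)carvone
Product: 14 methyl (2Z,5S)-5-formyl-6-[(tert-butyldimethylsilyloxy)methyl]-2-methylhepta-2,6-dienoate
Conditions: Pb(OAc)4, MeOH/PhH (1:1), 0 °C
Reagents that add atoms: methanol, CO
Why: Criegee-type cleavage of the α-hydroxy ketone in methanol turns the ring carbonyl into the methyl ester (C11) and the carbinol carbon into the aldehyde (C2); the ring alkene becomes the 12Z alkene and the carvone stereocentre (C1) is kept, the crude aldehyde being used at once to avoid epimerisation.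

Step 9
Reactants: 14 methyl (2Z,5S)-5-formyl-6-[(tert-butyldimethylsilyloxy)methyl]-2-methylhepta-2,6-dienoate; 15 1-propynylmagnesium bromide
Product: 16 methyl (2Z,5S,6R)-5-[3-(tert-butyldimethylsilyloxy)prop-1-en-2-yl]-6-hydroxy-2-methylnon-2-en-7-ynoate
Conditions: THF, −78 °C
Reagents that add atoms: none
Why: Felkin–Anh addition to the aldehyde (the ester is inert at −78 °C): with the branched alkenyl group C15 as the large substituent anti to the nucleophile and the C14 methylene inside, attack past H should give the (2R) carbinol (cembrane C2), the minor C2 epimer being removed by chromatography.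

Step 10
Reactants: 16 methyl (2Z,5S,6R)-5-[3-(tert-butyldimethylsilyloxy)prop-1-en-2-yl]-6-hydroxy-2-methylnon-2-en-7-ynoate
Product: 17 methyl (2Z,5S,6R)-5-[3-(tert-butyldimethylsilyloxy)prop-1-en-2-yl]-2-methyl-6-(triethylsilyloxy)non-2-en-7-ynoate
Conditions: TESCl, imidazole, DMAP (cat.), CH2Cl2, 0 °C
Reagents that add atoms: chlorotriethylsilane, CC[Si](Cl)(CC)CC
Why: silylation masks the propargylic hydroxyl for the enolate and metathesis steps, as a group more labile than the TBS ether to be placed on C11.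

Step 11
Reactants: 17 methyl (2Z,5S,6R)-5-[3-(tert-butyldimethylsilyloxy)prop-1-en-2-yl]-2-methyl-6-(triethylsilyloxy)non-2-en-7-ynoate
Product: 18 (2Z,5S,6R)-5-[3-(tert-butyldimethylsilyloxy)prop-1-en-2-yl]-N-methoxy-N,2-dimethyl-6-(triethylsilyloxy)non-2-en-7-ynamide
Conditions: MeNH(OMe)·HCl, i-PrMgCl, THF, −20 → 0 °C
Reagents that add atoms: N,O-dimethylhydroxylamine hydrochloride, CNOC.Cl
Why: aminolysis of the methyl ester by the magnesium amide gives the Weinreb amide directly; without an enolisable γ-activation step the Z-enoate geometry should be kept.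

Step 12
Reactants: 18 (2Z,5S,6R)-5-[3-(tert-butyldimethylsilyloxy)prop-1-en-2-yl]-N-methoxy-N,2-dimethyl-6-(triethylsilyloxy)non-2-en-7-ynamide
Product: 19 (3Z,6S,7R)-6-[3-(tert-butyldimethylsilyloxy)prop-1-en-2-yl]-3-methyl-7-(triethylsilyloxy)dec-3-en-8-yn-2-one
Conditions: MeMgBr, THF, 0 °C
Reagents that add atoms: methylmagnesium bromide, C[Mg]Br
Why: Weinreb ketone synthesis: the chelated tetrahedral adduct blocks over-addition and releases the C11 methyl ketone (C10 methyl) on work-up.

Step 13
Reactants: 19 (3Z,6S,7R)-6-[3-(tert-butyldimethylsilyloxy)prop-1-en-2-yl]-3-methyl-7-(triethylsilyloxy)dec-3-en-8-yn-2-one; 5 (E)-1-bromo-2-methylnon-2-en-7-yne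
Product: 21 (6E,11Z,14S,15R)-14-[3-(tert-butyldimethylsilyloxy)prop-1-en-2-yl]-7,11-dimethyl-15-(triethylsilyloxy)octadeca-6,11-diene-2,16-diyn-10-one, via lithium enolate 20 (not isolated)
Conditions: LDA, THF, −78 °C; then 5, DMPU, −78 → −30 °C
Reagents that add atoms: none
Why: kinetic α′-deprotonation of the methyl enone gives the cross-conjugated lithium enolate, which is alkylated by the reactive primary allylic bromide (SN2) to form C9–C10 without touching the Z-enone.

Step 14
Reactants: 21 (6E,11Z,14S,15R)-14-[3-(tert-butyldimethylsilyloxy)prop-1-en-2-yl]-7,11-dimethyl-15-(triethylsilyloxy)octadeca-6,11-diene-2,16-diyn-10-one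
Product: 22 (6E,10R,11Z,14S,15R)-14-[3-(tert-butyldimethylsilyloxy)prop-1-en-2-yl]-7,11-dimethyl-15-(triethylsilyloxy)octadeca-6,11-diene-2,16-diyn-10-ol
Conditions: (S)-Me-CBS (0.2 equiv), catecholborane, toluene, −78 °C
Reagents that add atoms: none
Why: Corey–Bakshi–Shibata reduction: with the α-methyl alkenyl group as the large and the C10 methylene as the small substituent, the (S)-oxazaborolidine should deliver hydride to give the (R)-carbinol (cembrane C11), and catecholborane at −78 °C does not hydroborate the alkynes or alkenes.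

Step 15
Reactants: 22 (6E,10R,11Z,14S,15R)-14-[3-(tert-butyldimethylsilyloxy)prop-1-en-2-yl]-7,11-dimethyl-15-(triethylsilyloxy)octadeca-6,11-diene-2,16-diyn-10-ol
Product: 23 (6E,10R,11Z,14S,15R)-10-(tert-butyldimethylsilyloxy)-14-[3-(tert-butyldimethylsilyloxy)prop-1-en-2-yl]-7,11-dimethyl-15-(triethylsilyloxy)octadeca-6,11-diene-2,16-diyne
Conditions: TBSOTf, 2,6-lutidine, CH2Cl2, −78 °C
Reagents that add atoms: tert-butyldimethylsilyl triflate, CC(C)(C)[Si](C)(C)OS(=O)(=O)C(F)(F)F
Why: silylation of the hindered allylic alcohol gives a secondary TBS ether that outlasts the later removal of the TES and primary TBS groups.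

Step 16
Reactants: 23 (6E,10R,11Z,14S,15R)-10-(tert-butyldimethylsilyloxy)-14-[3-(tert-butyldimethylsilyloxy)prop-1-en-2-yl]-7,11-dimethyl-15-(triethylsilyloxy)octadeca-6,11-diene-2,16-diyne
Product: 24 (1S,2R,7E,11R,12Z)-11,16-bis(tert-butyldimethylsilyloxy)-2-(triethylsilyloxy)cembra-7,12,15(17)-trien-3-yne
Conditions: [Mo(≡CC6H4-4-OMe)(OSiPh3)3] (10 mol%), 5 Å MS, toluene (2 mM), rt → 60 °C
Reagents that add atoms: none
Why: The molybdenum(VI) alkylidyne adds to a methyl-capped alkyne in a [2+2] step to a metallacyclobutadiene and cycloreverts, so that the substrate is loaded on the metal and the second alkyne is then engaged intramolecularly; the closest known reaction type is ring-closing alkyne metathesis of bis(methylalkynes) to macrocyclic propargylic silyl ethers with silanolate-ligated molybdenum alkylidynes. The 14-membered carbocycle closes by formation of C3≡C4 as a macrocyclisation at high dilution, driven by capture of 2-butyne in the molecular sieves, and a ring of this size should hold the linear C2–C3≡C4–C5 unit without undue strain. No stereocentre is formed, and C1, C2, C11 and the 7E and 12Z alkenes are carried through unchanged. The step needs alkyne-over-alkene chemoselectivity and tolerance of the branched propargylic site: the d0 alkylidyne does not engage the trisubstituted and 1,1-disubstituted alkenes, all three hydroxyls are silylated, and the methyl caps avoid the polymerisation seen with terminal alkynes.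

Step 17
Reactants: 24 (1S,2R,7E,11R,12Z)-11,16-bis(tert-butyldimethylsilyloxy)-2-(triethylsilyloxy)cembra-7,12,15(17)-trien-3-yne
Product: 25 (1S,2R,7E,11R,12Z)-11-(tert-butyldimethylsilyloxy)cembra-7,12,15(17)-trien-3-yne-2,16-diol
Conditions: CSA (0.1 equiv), MeOH/CH2Cl2 (1:1), 0 °C
Reagents that add atoms: none
Why: acid-catalysed methanolysis removes the TES ether and the primary allylic TBS ether much faster than the hindered secondary TBS ether on C11, freeing the propargylic hydroxyl needed for directed hydroalumination and the C16 hydroxyl needed for the lactone.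

Step 18
Reactants: 25 (1S,2R,7E,11R,12Z)-11-(tert-butyldimethylsilyloxy)cembra-7,12,15(17)-trien-3-yne-2,16-diol
Product: 27 (1S,2R,3Z,7E,11R,12Z)-11-(tert-butyldimethylsilyloxy)-4-iodocembra-3,7,12,15(17)-tetraene-2,16-diol, via alkenylaluminate 26 (not isolated)
Conditions: Red-Al, THF, 0 °C → rt; then I2, THF, −78 °C
Reagents that add atoms: iodine, II
Why: hydroxyl-directed anti-hydroalumination: the C2 alkoxide-bound aluminium hydride delivers hydride to C3 and aluminium to C4 in a five-membered oxa-aluminacycle, and iodinolysis with retention gives the iodoalkene with C2 and C5 trans; the cold quench should outrun iodoetherification of the other alkenes.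

Step 19
Reactants: 27 (1S,2R,3Z,7E,11R,12Z)-11-(tert-butyldimethylsilyloxy)-4-iodocembra-3,7,12,15(17)-tetraene-2,16-diol
Product: 28 (1S,2S,3E,7E,11R,12Z)-11-(tert-butyldimethylsilyloxy)cembra-3,7,12,15(17)-tetraene-2,16-diol
Conditions: MeZnCl (excess), Pd(PPh3)4 (5 mol%), THF, rt → 45 °C
Reagents that add atoms: methylzinc chloride, C[Zn]Cl
Why: Negishi cross-coupling replaces iodide by methyl (C18) with retention of alkene geometry, giving the E-C3=C4 alkene with the methyl cis to C2; the free hydroxyls are tolerated as zinc alkoxides.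

Step 20
Reactants: 28 (1S,2S,3E,7E,11R,12Z)-11-(tert-butyldimethylsilyloxy)cembra-3,7,12,15(17)-tetraene-2,16-diol
Product: 31 (1S,2S,3E,7E,11R,12Z)-11-(tert-butyldimethylsilyloxy)cembra-3,7,12,15(17)-tetraen-16,2-olide, via hydroxy enal 29 (not isolated), via lactol 30 (not isolated)
Conditions: TEMPO (0.2 equiv), PhI(OAc)2 (3 equiv), CH2Cl2, rt
Reagents that add atoms: none
Why: oxoammonium oxidation is selective for the primary allylic alcohol over the secondary C2 hydroxyl; the enal is captured by the C2 hydroxyl as a five-membered lactol that is oxidised on to the α-methylene-γ-lactone (oxidative lactonisation of a 2-methylene-1,4-diol).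

Step 21
Reactants: 31 (1S,2S,3E,7E,11R,12Z)-11-(tert-butyldimethylsilyloxy)cembra-3,7,12,15(17)-tetraen-16,2-olide
Product: 32 (1S,2S,3E,7S,8S,11R,12Z)-11-(tert-butyldimethylsilyloxy)-7,8-epoxycembra-3,12,15(17)-trien-16,2-olide
Conditions: L-fructose-derived Shi ketone (0.3 equiv), Oxone, K2CO3, Bu4NHSO4, MeCN/DMM/aq. Na2B4O7–EDTA, 0 °C
Reagents that add atoms: potassium peroxymonosulfate (Oxone), [K+].[O-]S(=O)(=O)OO
Why: Shi epoxidation through a spiro dioxirane transition state picks the isolated, electron-rich E-trisubstituted C7=C8 alkene (C3=C4 is deactivated by the allylic lactone oxygen, C12=C13 is Z and shielded by the C11 silyl ether, the methylene lactone is electron-poor); the usual D-fructose catalyst gives (R,R)-epoxides from such alkenes, so its enantiomer is chosen for the (7S,8S) oxirane.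

Step 22
Reactants: 32 (1S,2S,3E,7S,8S,11R,12Z)-11-(tert-butyldimethylsilyloxy)-7,8-epoxycembra-3,12,15(17)-trien-16,2-olide
Product: 33 (1S,2S,3E,7S,8S,11R,12Z)-7,8-epoxy-11-hydroxycembra-3,12,15(17)-trien-16,2-olide
Conditions: TBAF, AcOH (1:1), THF, 0 °C → rt
Reagents that add atoms: none
Why: buffered fluoride cleaves the silyl ether without the acid that would let the C11 hydroxyl open the epoxide to a tetrahydrofuran and without the basicity that would attack the methylene lactone.

Step 23
Reactants: 33 (1S,2S,3E,7S,8S,11R,12Z)-7,8-epoxy-11-hydroxycembra-3,12,15(17)-trien-16,2-olide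
Product: 34 (1S,2S,3E,7S,8S,11R,12Z)-7,8-epoxy-11-(methanesulfonyloxy)cembra-3,12,15(17)-trien-16,2-olide
Conditions: Ms2O, Et3N, CH2Cl2, −40 °C; used crude at once
Reagents that add atoms: methanesulfonic anhydride, CS(=O)(=O)OS(C)(=O)=O
Why: sulfonylation at oxygen keeps the C11 configuration, and the anhydride avoids the chloride ion that would displace a secondary allylic mesylate.

Step 24
Reactants: 34 (1S,2S,3E,7S,8S,11R,12Z)-7,8-epoxy-11-(methanesulfonyloxy)cembra-3,12,15(17)-trien-16,2-olide
Product: 36 (1S,2S,3E,7S,8R,11S,12Z)-8,11-epidioxy-7-hydroxycembra-3,12,15(17)-trien-16,2-olide, via hydroperoxide 35 (not isolated)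
Conditions: H2O2 (anhydrous, in Et2O), MoO2(acac)2 (10 mol%), 2,6-di-tert-butyl-4-methylpyridine, Et2O, −20 °C → rt
Reagents that add atoms: hydrogen peroxide, OO
Why: Proposed new method: the Mo(VI)–peroxo species should activate the trisubstituted oxirane so that H2O2 opens it at the tertiary carbon C8 with inversion (8R) while the C7–O bond is untouched (7S), and the tertiary hydroperoxide, a better nucleophile than the C7 hydroxyl, should then displace the activated allylic mesylate in a 6-exo-tet SN2 closure with inversion (11R → 11S), the hindered pyridine taking up the sulfonic acid; the reverse order (SN2 by H2O2 at C11, then opening of the epoxide by the C11 hydroperoxide) leads to the same dioxane; the closest known reactions are Mo-catalysed perhydrolysis of epoxides to β-hydroxy hydroperoxides and cyclisation of hydroperoxy sulfonates to 1,2-dioxanes, which have not been combined in one flask on a secondary allylic mesylate.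

Step 25
Reactants: 36 (1S,2S,3E,7S,8R,11S,12Z)-8,11-epidioxy-7-hydroxycembra-3,12,15(17)-trien-16,2-olide
Product: 37 denticulatolide
Conditions: Ac2O, pyridine, DMAP (cat.), CH2Cl2, 0 °C → rt
Reagents that add atoms: acetic anhydride, CC(=O)OC(C)=O
Why: DMAP-catalysed acetylation of the hindered secondary C7 hydroxyl under mild conditions that a dialkyl peroxide and the methylene lactone should tolerate.

**Compound list**

1 | hex-4-yn-1-ol | CC#CCCO | starting material
2 | hex-4-ynal | CC#CCCC=O | intermediate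
3 | ethyl (E)-2-methylnon-2-en-7-ynoate | CCOC(=O)/C(C)=C/CCC#CC | intermediate
4 | (E)-2-methylnon-2-en-7-yn-1-ol | OC/C(C)=C/CCC#CC | intermediate
5 | (E)-1-bromo-2-methylnon-2-en-7-yne | BrC/C(C)=C/CCC#CC | intermediate
6 | (R)-(−)-carvone | CC1=CC[C@@H](C(C)=C)CC1=O | starting material
7 | (R)-10-chlorocarvone | CC1=CC[C@@H](C(=C)CCl)CC1=O | intermediate
8 | (R)-10-acetoxycarvone | CC1=CC[C@@H](C(=C)COC(C)=O)CC1=O | intermediate
9 | (R)-10-hydroxycarvone | CC1=CC[C@@H](C(=C)CO)CC1=O | intermediate
10 | (R)-10-(tert-butyldimethylsilyloxy)carvone | CC1=CC[C@@H](C(=C)CO[Si](C)(C)C(C)(C)C)CC1=O | intermediate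
11 | trimethylsilyl dienol ether of 10 (enol ether at the α′-carbon) | CC1=CC[C@@H](C(=C)CO[Si](C)(C)C(C)(C)C)C=C1O[Si](C)(C)C | intermediate
12 | trans-6-(trimethylsilyloxy)-10-(tert-butyldimethylsilyloxy)carvone | CC1=CC[C@@H](C(=C)CO[Si](C)(C)C(C)(C)C)[C@H](O[Si](C)(C)C)C1=O | intermediate
13 | trans-6-hydroxy-10-(tert-butyldimethylsilyloxy)carvone | CC1=CC[C@@H](C(=C)CO[Si](C)(C)C(C)(C)C)[C@H](O)C1=O | intermediate
14 | methyl (2Z,5S)-5-formyl-6-[(tert-butyldimethylsilyloxy)methyl]-2-methylhepta-2,6-dienoate | COC(=O)/C(C)=C\C[C@@H](C(=C)CO[Si](C)(C)C(C)(C)C)C=O | intermediate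
15 | 1-propynylmagnesium bromide | CC#C[Mg]Br | starting material
16 | methyl (2Z,5S,6R)-5-[3-(tert-butyldimethylsilyloxy)prop-1-en-2-yl]-6-hydroxy-2-methylnon-2-en-7-ynoate | CC#C[C@H](O)[C@H](C(=C)CO[Si](C)(C)C(C)(C)C)C/C=C(C)\C(=O)OC | intermediate
17 | methyl (2Z,5S,6R)-5-[3-(tert-butyldimethylsilyloxy)prop-1-en-2-yl]-2-methyl-6-(triethylsilyloxy)non-2-en-7-ynoate | CC#C[C@H](O[Si](CC)(CC)CC)[C@H](C(=C)CO[Si](C)(C)C(C)(C)C)C/C=C(C)\C(=O)OC | intermediate
18 | Weinreb amide of 17 | CC#C[C@H](O[Si](CC)(CC)CC)[C@H](C(=C)CO[Si](C)(C)C(C)(C)C)C/C=C(C)\C(=O)N(C)OC | intermediate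
19 | (3Z,6S,7R)-6-[3-(tert-butyldimethylsilyloxy)prop-1-en-2-yl]-3-methyl-7-(triethylsilyloxy)dec-3-en-8-yn-2-one | CC#C[C@H](O[Si](CC)(CC)CC)[C@H](C(=C)CO[Si](C)(C)C(C)(C)C)C/C=C(C)\C(C)=O | intermediate
20 | lithium enolate of 19 (cross-conjugated, at the methyl carbon) | CC#C[C@H](O[Si](CC)(CC)CC)[C@H](C(=C)CO[Si](C)(C)C(C)(C)C)C/C=C(C)\C(=C)O[Li] | intermediate
21 | (6E,11Z,14S,15R)-14-[3-(tert-butyldimethylsilyloxy)prop-1-en-2-yl]-7,11-dimethyl-15-(triethylsilyloxy)octadeca-6,11-diene-2,16-diyn-10-one | CC#C[C@H](O[Si](CC)(CC)CC)[C@H](C(=C)CO[Si](C)(C)C(C)(C)C)C/C=C(C)\C(=O)CC/C(C)=C/CCC#CC | intermediate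
22 | (10R)-alcohol from 21 (cembrane C11 carbinol) | CC#C[C@H](O[Si](CC)(CC)CC)[C@H](C(=C)CO[Si](C)(C)C(C)(C)C)C/C=C(C)\[C@H](O)CC/C(C)=C/CCC#CC | intermediate
23 | tris-silylated bis(methylalkyne), 10-O-TBS ether of 22 | CC#C[C@H](O[Si](CC)(CC)CC)[C@H](C(=C)CO[Si](C)(C)C(C)(C)C)C/C=C(C)\[C@H](O[Si](C)(C)C(C)(C)C)CC/C(C)=C/CCC#CC | intermediate
24 | (1S,2R,7E,11R,12Z)-11,16-bis(tert-butyldimethylsilyloxy)-2-(triethylsilyloxy)cembra-7,12,15(17)-trien-3-yne (14-membered cycloalkyne) | C1#CCC/C=C(\C)CC[C@@H](O[Si](C)(C)C(C)(C)C)/C(C)=C\C[C@@H](C(=C)CO[Si](C)(C)C(C)(C)C)[C@H]1O[Si](CC)(CC)CC | intermediate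
25 | (1S,2R,7E,11R,12Z)-11-(tert-butyldimethylsilyloxy)cembra-7,12,15(17)-trien-3-yne-2,16-diol | C1#CCC/C=C(\C)CC[C@@H](O[Si](C)(C)C(C)(C)C)/C(C)=C\C[C@@H](C(=C)CO)[C@H]1O | intermediate
26 | cyclic alkenylaluminate (Al on C4 and on the C2 oxygen; simplified as the disodium salt) | [Na+].[Na+].COCCO[Al-]1(OCCOC)O[C@H]2/C=C1/CC/C=C(\C)CC[C@@H](O[Si](C)(C)C(C)(C)C)/C(C)=C\C[C@H]2C(=C)C[O-] | intermediate
27 | (1S,2R,3Z,7E,11R,12Z)-11-(tert-butyldimethylsilyloxy)-4-iodocembra-3,7,12,15(17)-tetraene-2,16-diol | O[C@H]1/C=C(\I)CC/C=C(\C)CC[C@@H](O[Si](C)(C)C(C)(C)C)/C(C)=C\C[C@H]1C(=C)CO | intermediate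
28 | (1S,2S,3E,7E,11R,12Z)-11-(tert-butyldimethylsilyloxy)cembra-3,7,12,15(17)-tetraene-2,16-diol | O[C@H]1/C=C(\C)CC/C=C(\C)CC[C@@H](O[Si](C)(C)C(C)(C)C)/C(C)=C\C[C@H]1C(=C)CO | intermediate
29 | C16 aldehyde of 28 (2-hydroxy enal) | O[C@H]1/C=C(\C)CC/C=C(\C)CC[C@@H](O[Si](C)(C)C(C)(C)C)/C(C)=C\C[C@H]1C(=C)C=O | intermediate
30 | C16 lactol (five-membered, closed onto the C2 oxygen; C16 epimers) | C=C1C(O)O[C@H]2/C=C(\C)CC/C=C(\C)CC[C@@H](O[Si](C)(C)C(C)(C)C)/C(C)=C\C[C@@H]12 | intermediate
31 | (1S,2S,3E,7E,11R,12Z)-11-(tert-butyldimethylsilyloxy)cembra-3,7,12,15(17)-tetraen-16,2-olide | C=C1C(=O)O[C@H]2/C=C(\C)CC/C=C(\C)CC[C@@H](O[Si](C)(C)C(C)(C)C)/C(C)=C\C[C@@H]12 | intermediate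
32 | (1S,2S,3E,7S,8S,11R,12Z)-11-(tert-butyldimethylsilyloxy)-7,8-epoxycembra-3,12,15(17)-trien-16,2-olide | C=C1C(=O)O[C@H]2/C=C(\C)CC[C@@H]3O[C@@]3(C)CC[C@@H](O[Si](C)(C)C(C)(C)C)/C(C)=C\C[C@@H]12 | intermediate
33 | (1S,2S,3E,7S,8S,11R,12Z)-7,8-epoxy-11-hydroxycembra-3,12,15(17)-trien-16,2-olide | C=C1C(=O)O[C@H]2/C=C(\C)CC[C@@H]3O[C@@]3(C)CC[C@@H](O)/C(C)=C\C[C@@H]12 | intermediate
34 | (1S,2S,3E,7S,8S,11R,12Z)-7,8-epoxy-11-(methanesulfonyloxy)cembra-3,12,15(17)-trien-16,2-olide | C=C1C(=O)O[C@H]2/C=C(\C)CC[C@@H]3O[C@@]3(C)CC[C@@H](OS(C)(=O)=O)/C(C)=C\C[C@@H]12 | intermediate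
35 | (1S,2S,3E,7S,8R,11R,12Z)-8-hydroperoxy-7-hydroxy-11-(methanesulfonyloxy)cembra-3,12,15(17)-trien-16,2-olide | C=C1C(=O)O[C@H]2/C=C(\C)CC[C@H](O)[C@@](OO)(C)CC[C@@H](OS(C)(=O)=O)/C(C)=C\C[C@@H]12 | intermediate
36 | (1S,2S,3E,7S,8R,11S,12Z)-8,11-epidioxy-7-hydroxycembra-3,12,15(17)-trien-16,2-olide (7-deacetyl compound) | C=C1C(=O)O[C@H]2/C=C(\C)CC[C@H](O)[C@@]3(C)CC[C@H](OO3)/C(C)=C\C[C@@H]12 | intermediate
37 | denticulatolide | C=C1C(=O)O[C@H]2/C=C(\C)CC[C@H](OC(C)=O)[C@@]3(C)CC[C@H](OO3)/C(C)=C\C[C@@H]12 | target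

**Step count and risks**

Total step count: 25. Longest linear sequence: 22 steps (steps 4–25, from (R)-carvone 6 to 37); bromide 5 is made in 3 steps and joins at step 13.

Steps most likely to fail:

1. Step 24 (Proposed new method). What may go wrong: the secondary allylic mesylate ionises before the SN2 event, which scrambles C11, allows SN2′ capture at C13 or elimination to a diene; the C7 hydroxyl closes a tetrahydropyran in place of the hydroperoxide; or the β-hydroxy hydroperoxide fragments under acid. The fallback avoids any leaving group on the allylic carbon and uses known chemistry (Mo-catalysed epoxide perhydrolysis, then ionic reduction of a cyclic peroxyhemiketal through its peroxycarbenium ion). It sets out from epoxy alcohol 33. MnO2 in CH2Cl2 should oxidise the allylic C11 hydroxyl to (1S,2S,3E,7S,8S,12Z)-7,8-epoxy-11-oxocembra-3,12,15(17)-trien-16,2-olide F1. Ethereal H2O2 with MoO2(acac)2 should open the epoxide at C8 as in the main route, and the C8 hydroperoxide should add to the C11 ketone to give the cyclic peroxyhemiketal, 8,11-epidioxy-7,11-dihydroxycembra-3,12,15(17)-trien-16,2-olide F2. Et3SiH with catalytic TMSOTf in CH2Cl2 at −78 °C should then reduce the hemiketal carbon, and the route is rejoined at 36. In this variant C11 is set by hydride delivery to the ring peroxycarbenium ion, so its configuration would have to be established.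

2. Step 21. What may go wrong: oxygen is delivered to the wrong face of C7=C8 because the conformation of the macrolactone, not the catalyst, decides the face (peripheral attack); some epoxidation at C3=C4 is a lesser concern. The fallback turns the ring's own facial preference round by an anti-addition/inversion sequence and sets out from lactone 31. NBS in THF/H2O at 0 °C should form the bromonium ion on the face the ring prefers, and water should open it anti at the tertiary carbon to give the bromohydrin, (7R,8S)-7-bromo-11-(tert-butyldimethylsilyloxy)-8-hydroxycembra-3,12,15(17)-trien-16,2-olide F3. DBU in CH2Cl2 at 0 °C should close the oxirane by displacement of bromide with inversion at C7, placing the epoxide oxygen on the face opposite to direct epoxidation, and the route is rejoined at 32.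

3. Step 9. What may go wrong: poor Felkin–Anh facial discrimination between the alkenyl and the methylene substituent in the Grignard addition, giving a mixture at C2. The fallback replaces substrate control by reagent control and sets out from 16 obtained as a mixture of C2 epimers. Dess–Martin periodinane (NaHCO3, CH2Cl2) should give the ynone, methyl (2Z,5S)-5-[3-(tert-butyldimethylsilyloxy)prop-1-en-2-yl]-2-methyl-6-oxonon-2-en-7-ynoate F4. Noyori asymmetric transfer hydrogenation with RuCl[(R,R)-TsDPEN](p-cymene) in 2-propanol at rt, the catalyst antipode that gives (R)-propargylic alcohols from alkynyl ketones, should return 16 as the (6R) carbinol under neutral conditions that spare the α-stereocentre.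

Further compounds
F1 | step 24 | (1S,2S,3E,7S,8S,12Z)-7,8-epoxy-11-oxocembra-3,12,15(17)-trien-16,2-olide | C=C1C(=O)O[C@H]2/C=C(\C)CC[C@@H]3O[C@@]3(C)CCC(=O)/C(C)=C\C[C@@H]12
F2 | step 24 | (1S,2S,3E,7S,8R,12Z)-8,11-epidioxy-7,11-dihydroxycembra-3,12,15(17)-trien-16,2-olide (cyclic peroxyhemiketal, C11 unassigned) | C=C1C(=O)O[C@H]2/C=C(\C)CC[C@H](O)[C@@]3(C)CCC(O)(OO3)/C(C)=C\C[C@@H]12
F3 | step 21 | (1S,2S,3E,7R,8S,11R,12Z)-7-bromo-11-(tert-butyldimethylsilyloxy)-8-hydroxycembra-3,12,15(17)-trien-16,2-olide | C=C1C(=O)O[C@H]2/C=C(\C)CC[C@@H](Br)[C@](O)(C)CC[C@@H](O[Si](C)(C)C(C)(C)C)/C(C)=C\C[C@@H]12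
F4 | step 9 | methyl (2Z,5S)-5-[3-(tert-butyldimethylsilyloxy)prop-1-en-2-yl]-2-methyl-6-oxonon-2-en-7-ynoate | CC#CC(=O)[C@H](C(=C)CO[Si](C)(C)C(C)(C)C)C/C=C(C)\C(=O)OC
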